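**Retrosynthetic overview**

- Feature: on the benzene ring the carboxyl carbon C1 sits between the oxygen-bearing C2 and the chain-bearing C6 (second oxygen on C4). The contiguous C2–C1–C6 pattern is the footprint of a 3-alkoxybenzyne (aryne carbons C1/C6, directing oxygen on C2) that takes up an alkyllithium and then CO2.
- End-game (functional-group changes only): C10 acetate ⇐ C10 silyl ether; the two phenols ⇐ MOM ethers.
- Key disconnection: C6–C1′ and C1–CO2H are cut together, giving 1,2-dibromo-3,5-bis(methoxymethoxy)benzene, the C15 alkyllithium and CO2.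
- Fragments: the dibromide comes from 5-bromoresorcinol (MOM protection, ring bromination). The alkyllithium comes from (R)-oct-1-yn-3-ol and 1,7-dibromoheptane (acetylide alkylation, Z-selective semihydrogenation, Br→I, I→Li).
- Rings and stereo: no ring is formed, the benzene ring is bought; the C10 centre is bought and never touched at carbon; the 8Z alkene comes from the alkyne.

Key step: step 7

Assumption: (R)-oct-1-yn-3-ol of high enantiomeric purity is purchased; the alkyllithium is generated in a separate flask within step 7 and used at once.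

**Step 1**
Reactants: 1 5-bromoresorcinol
Product: 2 1-bromo-3,5-bis(methoxymethoxy)benzene
Conditions: MOMCl (2.6 equiv), i-Pr2NEt (3 equiv), CH2Cl2, 0 °C → rt
Reagents that add atoms: chloromethyl methyl ether (MOMCl), COCCl
Why: Base-mediated O-alkylation of both phenols with the α-chloro ether (MOM protection, Williamson-type) should be fast and leaves the aryl bromide untouched.

**Step 2**
Reactants: 2 1-bromo-3,5-bis(methoxymethoxy)benzene
Product: 3 1,2-dibromo-3,5-bis(methoxymethoxy)benzene
Conditions: NBS (1.0 equiv), MeCN, 0 °C → rt, dark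
Reagents that add atoms: N-bromosuccinimide, O=C1CCC(=O)N1Br
Why: Electrophilic aromatic bromination with NBS should go to the ring carbon next to bromine, which is ortho to one OMOM and para to the other, as is usual for 5-substituted resorcinol diethers, because the carbon between the two OMOM groups is more hindered, and the neutral conditions spare the acetals.

**Step 3**
Reactants: 4 (R)-oct-1-yn-3-ol
Product: 5 (R)-tert-butyldimethyl(oct-1-yn-3-yloxy)silane
Conditions: TBSCl, imidazole, DMF, rt
Reagents that add atoms: tert-butyldimethylsilyl chloride, CC(C)(C)[Si](C)(C)Cl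
Why: Imidazole-promoted silylation of the secondary propargylic alcohol does not touch the C–O bond, so the purchased (R) centre is carried over unchanged.

**Step 4**
Reactants: 5 (R)-tert-butyldimethyl(oct-1-yn-3-yloxy)silane; 6 1,7-dibromoheptane
Product: 8 (R)-1-bromo-10-(tert-butyldimethylsilyloxy)pentadec-8-yne, via lithium acetylide 7 (not isolated)
Conditions: n-BuLi (1.05 equiv), THF, −78 °C; then 6 (4 equiv), DMPU, −78 °C → rt
Reagents that add atoms: none
Why: Deprotonation of the terminal alkyne and SN2 alkylation of the lithium acetylide by a primary bromide in THF–DMPU is standard, the excess of dibromide suppresses reaction at both ends, and the stereocentre is not involved.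

**Step 5**
Reactants: 8 (R)-1-bromo-10-(tert-butyldimethylsilyloxy)pentadec-8-yne
Product: 9 (R,Z)-1-bromo-10-(tert-butyldimethylsilyloxy)pentadec-8-ene
Conditions: H2 (1 atm), Pd/CaCO3 poisoned with Pb(OAc)2, quinoline, hexane–EtOAc, rt
Reagents that add atoms: none
Why: Lindlar-type semihydrogenation delivers both hydrogens syn on the poisoned palladium surface, which sets the 8Z geometry and stops at the alkene, while the alkyl bromide, silyl ether and stereocentre are not affected.

**Step 6**
Reactants: 9 (R,Z)-1-bromo-10-(tert-butyldimethylsilyloxy)pentadec-8-ene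
Product: 10 (R,Z)-10-(tert-butyldimethylsilyloxy)-1-iodopentadec-8-ene
Conditions: NaI (5 equiv), acetone, reflux
Reagents that add atoms: sodium iodide, [Na+].[I-]
Why: Finkelstein halide exchange (SN2 at the primary carbon, driven by precipitation of NaBr) gives the iodide needed for clean lithium–iodine exchange.

**Step 7**
Reactants: 3 1,2-dibromo-3,5-bis(methoxymethoxy)benzene; 10 (R,Z)-10-(tert-butyldimethylsilyloxy)-1-iodopentadec-8-ene; 11 carbon dioxide
Product: 16 2,4-bis(methoxymethoxy)-6-[(8Z,10R)-10-(tert-butyldimethylsilyloxy)pentadec-8-enyl]benzoic acid, via chain alkyllithium 12 (not isolated), via ortho-bromoaryllithium 13 (not isolated), via aryne 14 (not isolated), via adduct aryllithium 15 (not isolated)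
Conditions: flask A: 10 (1.2 equiv), t-BuLi (2.4 equiv), Et2O–pentane, −78 °C; flask B: 3 (1.0 equiv), n-BuLi (1.0 equiv), THF–Et2O, −100 °C; A into B by cannula at −100 °C, then → −20 °C; CO2 (dry gas), −78 → 0 °C; cold 0.5 M HCl to pH 4
Reagents that add atoms: none
Why: In flask A the primary iodide undergoes lithium–iodine exchange with two equivalents of t-BuLi (the second destroys the tert-butyl iodide) to give alkyllithium 12, while in flask B n-BuLi exchanges one bromine of 3 (expected to be the one flanked by OMOM; either bromine leads to the same aryne) to give ortho-bromoaryllithium 13, which should persist at −100 °C. On warming with 12 present, 13 loses LiBr to give aryne 14, 12 adds to the aryne carbon remote from the flanking OMOM (C6–C1′ bond), and the resulting aryllithium 15, with lithium on the carbon between OMOM and the new chain, is trapped by CO2 (C1–CO2H bond). The closest known reaction type is the carbolithiation of 3-alkoxybenzynes by alkyllithiums followed by carboxylation, an established entry to 6-alkylsalicylic acids. No ring is closed and no stereocentre is formed; the C10 centre, the Z-alkene and the silyl ether are spectators that tolerate organolithiums at low temperature. The step needs regioselective addition to the aryne, and this is secured by the OMOM group next to one aryne terminus, which makes the distal carbon the electrophilic one (inductive stabilisation and lithium chelation of the developing ortho anion, plus lower steric hindrance) and outweighs the weak opposite bias of the remote second OMOM. Competition from n-BuLi is avoided because it is consumed by the exchange before 12 is added and before the aryne is released.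

**Step 8**
Reactants: 16 2,4-bis(methoxymethoxy)-6-[(8Z,10R)-10-(tert-butyldimethylsilyloxy)pentadec-8-enyl]benzoic acid
Product: 17 6-[(8Z,10R)-10-hydroxypentadec-8-enyl]-2,4-bis(methoxymethoxy)benzoic acid
Conditions: Bu4NF (3 equiv), THF, 0 °C → rt; cold 0.5 M HCl to pH 4
Reagents that add atoms: none
Why: Fluoride attacks silicon (strong Si–F bond) and cleaves only the Si–O bond, so the allylic alcohol is freed with retention while the MOM acetals, the alkene and the carboxylate are inert to Bu4NF.

**Step 9**
Reactants: 17 6-[(8Z,10R)-10-hydroxypentadec-8-enyl]-2,4-bis(methoxymethoxy)benzoic acid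
Product: 19 6-[(8Z,10R)-10-acetoxypentadec-8-enyl]-2,4-bis(methoxymethoxy)benzoic acid, via mixed anhydride 18 (not isolated)
Conditions: Ac2O (3 equiv), pyridine, DMAP (cat.), CH2Cl2, 0 °C → rt; then H2O–THF, rt; cold 0.5 M HCl to pH 4
Reagents that add atoms: acetic anhydride, CC(=O)OC(C)=O
Why: DMAP-catalysed acylation with Ac2O acetylates the secondary allylic alcohol with retention (the C–O bond is not broken), and the hindered 2,6-disubstituted benzoic acid, converted in passing into mixed anhydride 18, is returned by hydrolysis in the aqueous pyridine quench.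

**Step 10**
Reactants: 19 6-[(8Z,10R)-10-acetoxypentadec-8-enyl]-2,4-bis(methoxymethoxy)benzoic acid
Product: 20 6-[(8Z,10R)-10-acetoxypentadec-8-enyl]-2,4-dihydroxybenzoic acid (target)
Conditions: ZnBr2 (2 equiv), n-PrSH (4 equiv), CH2Cl2, 0 °C, short contact; pH 4 buffer, no heating
Reagents that add atoms: none
Why: Lewis-acid-assisted cleavage of the aryl MOM acetals with thiol capture of the methoxymethyl cation (a known rapid MOM-deprotection protocol) runs at 0 °C without protic acid or alcohol, so the allylic acetate, the Z-alkene and the stereocentre should survive, and the thiol keeps formaldehyde equivalents away from the resorcinol ring and the carboxyl group.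

**Compound list**

1 | 5-bromoresorcinol | Oc1cc(O)cc(Br)c1 | starting material
2 | 1-bromo-3,5-bis(methoxymethoxy)benzene | COCOc1cc(Br)cc(OCOC)c1 | intermediate
3 | 1,2-dibromo-3,5-bis(methoxymethoxy)benzene | Brc1cc(OCOC)cc(OCOC)c1Br | intermediate
4 | (R)-oct-1-yn-3-ol | CCCCC[C@H](C#C)O | starting material
5 | (R)-tert-butyldimethyl(oct-1-yn-3-yloxy)silane | CCCCC[C@H](C#C)O[Si](C)(C)C(C)(C)C | intermediate
6 | 1,7-dibromoheptane | BrCCCCCCCBr | starting material
7 | lithium (R)-3-(tert-butyldimethylsilyloxy)oct-1-yn-1-ide | CCCCC[C@H](C#C[Li])O[Si](C)(C)C(C)(C)C | intermediate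
8 | (R)-1-bromo-10-(tert-butyldimethylsilyloxy)pentadec-8-yne | CCCCC[C@H](C#CCCCCCCCBr)O[Si](C)(C)C(C)(C)C | intermediate
9 | (R,Z)-1-bromo-10-(tert-butyldimethylsilyloxy)pentadec-8-ene | CCCCC[C@H](/C=C\CCCCCCCBr)O[Si](C)(C)C(C)(C)C | intermediate
10 | (R,Z)-10-(tert-butyldimethylsilyloxy)-1-iodopentadec-8-ene | CCCCC[C@H](/C=C\CCCCCCCI)O[Si](C)(C)C(C)(C)C | intermediate
11 | carbon dioxide | O=C=O | starting material
12 | (R,Z)-10-(tert-butyldimethylsilyloxy)pentadec-8-enyllithium | CCCCC[C@H](/C=C\CCCCCCC[Li])O[Si](C)(C)C(C)(C)C | intermediate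
13 | [2-bromo-4,6-bis(methoxymethoxy)phenyl]lithium | [Li]c1c(Br)cc(OCOC)cc1OCOC | intermediate
14 | 3,5-bis(methoxymethoxy)benzyne (1,2-didehydro-3,5-bis(methoxymethoxy)benzene) | COCOC1=CC(OCOC)=CC#C1 | intermediate
15 | {2-[(8Z,10R)-10-(tert-butyldimethylsilyloxy)pentadec-8-enyl]-4,6-bis(methoxymethoxy)phenyl}lithium | CCCCC[C@H](/C=C\CCCCCCCc1cc(OCOC)cc(OCOC)c1[Li])O[Si](C)(C)C(C)(C)C | intermediate
16 | 2,4-bis(methoxymethoxy)-6-[(8Z,10R)-10-(tert-butyldimethylsilyloxy)pentadec-8-enyl]benzoic acid | CCCCC[C@H](/C=C\CCCCCCCc1cc(OCOC)cc(OCOC)c1C(=O)O)O[Si](C)(C)C(C)(C)C | intermediate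
17 | 6-[(8Z,10R)-10-hydroxypentadec-8-enyl]-2,4-bis(methoxymethoxy)benzoic acid | CCCCC[C@H](/C=C\CCCCCCCc1cc(OCOC)cc(OCOC)c1C(=O)O)O | intermediate
18 | acetic 6-[(8Z,10R)-10-acetoxypentadec-8-enyl]-2,4-bis(methoxymethoxy)benzoic anhydride | CCCCC[C@H](/C=C\CCCCCCCc1cc(OCOC)cc(OCOC)c1C(=O)OC(C)=O)OC(C)=O | intermediate
19 | 6-[(8Z,10R)-10-acetoxypentadec-8-enyl]-2,4-bis(methoxymethoxy)benzoic acid | CCCCC[C@H](/C=C\CCCCCCCc1cc(OCOC)cc(OCOC)c1C(=O)O)OC(C)=O | intermediate
20 | 6-[(8Z,10R)-10-acetoxypentadec-8-enyl]-2,4-dihydroxybenzoic acid | CCCCC[C@H](/C=C\CCCCCCCc1cc(O)cc(O)c1C(=O)O)OC(C)=O | target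

**Totals**

Total step count: 10. Longest linear sequence: 8 steps (4 → 20 through steps 3–10); the aryl branch (steps 1–2) joins at step 7.

**Steps most likely to fail**

Step 7 (key step). The aryne may be consumed by the ortho-bromoaryllithium or by the product aryllithium instead of by the chain alkyllithium, LiBr may be lost before the nucleophile has been added, or the addition may lose regiocontrol. The fallback uses no aryne; it sets out from 2 and 10 and rejoins the route at aryllithium 15, which is carboxylated to 16 as in step 7. Bromide 2 is converted with Mg in THF into [3,5-bis(methoxymethoxy)phenyl]magnesium bromide F1, which is coupled with iodide 10 under Li2CuCl4 catalysis (THF, −10 °C → rt; copper-catalysed Grignard–alkyl halide coupling) to give 1-[(8Z,10R)-10-(tert-butyldimethylsilyloxy)pentadec-8-enyl]-3,5-bis(methoxymethoxy)benzene F2. NBS in MeCN at 0 °C should then brominate the ring carbon between the chain and an OMOM group (ortho to one oxygen, para to the other) to give 2-bromo-1-[(8Z,10R)-10-(tert-butyldimethylsilyloxy)pentadec-8-enyl]-3,5-bis(methoxymethoxy)benzene F3. Bromine–lithium exchange on F3 (n-BuLi, THF, −78 °C) gives 15, and CO2 followed by the pH 4 work-up gives 16.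

Step 10. The allylic acetate may ionise or be displaced by the thiol under the Lewis acid, the C4 acetal may cleave incompletely, or the β-resorcylic acid may decarboxylate if warmed. The fallback reorders the end-game; it sets out from 16 and comes back at target 20. Methanolic HCl (about 1 M, 0 °C → rt) removes both MOM groups and the silyl ether together to give 2,4-dihydroxy-6-[(8Z,10R)-10-hydroxypentadec-8-enyl]benzoic acid F4. Exhaustive acetylation (Ac2O, pyridine, DMAP) gives acetic 2,4-diacetoxy-6-[(8Z,10R)-10-acetoxypentadec-8-enyl]benzoic anhydride F5, which an aqueous quench converts into 2,4-diacetoxy-6-[(8Z,10R)-10-acetoxypentadec-8-enyl]benzoic acid F6. Pyrrolidine (MeCN, 0 °C → rt) then cleaves the two aryl acetates by aminolysis, far faster than the secondary alkyl acetate, and acidification to pH 4 gives 20.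

Step 4. The acetylide may alkylate both ends of the dibromide, or HBr may be eliminated from the electrophile, which lowers the supply of the chain. The fallback uses an electrophile with two different halides; it sets out from 5 (through acetylide 7) and comes back at iodide 10. Acetylide 7 is alkylated with 1-bromo-7-chloroheptane (ClCCCCCCCBr) in THF–DMPU, where only the bromide end reacts, to give (R)-10-(tert-butyldimethylsilyloxy)-1-chloropentadec-8-yne F7. Semihydrogenation over Pd/CaCO3 poisoned with Pb(OAc)2 with quinoline gives (R,Z)-10-(tert-butyldimethylsilyloxy)-1-chloropentadec-8-ene F8, and NaI in refluxing 2-butanone converts F8 into 10.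

**Further compounds**

F1 | step 7 | [3,5-bis(methoxymethoxy)phenyl]magnesium bromide | COCOc1cc(OCOC)cc([Mg]Br)c1
F2 | step 7 | 1-[(8Z,10R)-10-(tert-butyldimethylsilyloxy)pentadec-8-enyl]-3,5-bis(methoxymethoxy)benzene | CCCCC[C@H](/C=C\CCCCCCCc1cc(OCOC)cc(OCOC)c1)O[Si](C)(C)C(C)(C)C
F3 | step 7 | 2-bromo-1-[(8Z,10R)-10-(tert-butyldimethylsilyloxy)pentadec-8-enyl]-3,5-bis(methoxymethoxy)benzene | CCCCC[C@H](/C=C\CCCCCCCc1cc(OCOC)cc(OCOC)c1Br)O[Si](C)(C)C(C)(C)C
F4 | step 10 | 2,4-dihydroxy-6-[(8Z,10R)-10-hydroxypentadec-8-enyl]benzoic acid | CCCCC[C@H](/C=C\CCCCCCCc1cc(O)cc(O)c1C(=O)O)O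
F5 | step 10 | acetic 2,4-diacetoxy-6-[(8Z,10R)-10-acetoxypentadec-8-enyl]benzoic anhydride | CCCCC[C@H](/C=C\CCCCCCCc1cc(OC(C)=O)cc(OC(C)=O)c1C(=O)OC(C)=O)OC(C)=O
F6 | step 10 | 2,4-diacetoxy-6-[(8Z,10R)-10-acetoxypentadec-8-enyl]benzoic acid | CCCCC[C@H](/C=C\CCCCCCCc1cc(OC(C)=O)cc(OC(C)=O)c1C(=O)O)OC(C)=O
F7 | step 4 | (R)-10-(tert-butyldimethylsilyloxy)-1-chloropentadec-8-yne | CCCCC[C@H](C#CCCCCCCCCl)O[Si](C)(C)C(C)(C)C
F8 | step 4 | (R,Z)-10-(tert-butyldimethylsilyloxy)-1-chloropentadec-8-ene | CCCCC[C@H](/C=C\CCCCCCCCl)O[Si](C)(C)C(C)(C)C
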